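Ring B of the tetralone is cut at both of its bonds to ring A, C1–C8a and C4–C4a. Ring A is then veratrole, whose two adjacent free carbons (future C4a and C8a) each lie para to a methoxy group, while C4 (benzylic to ring C, para to its 4'-methoxy) and C1 (acyl) are the electrophilic ends of a γ-lactone. In one operation triflic acid ionises an enantioenriched 5-aryl-3,4-dimethylbutyrolactone, veratrole captures the cation, and the liberated acid acylates the neighbouring carbon. The lactone, whose ring is absent from the target, comes from desymmetrised meso-2,3-dimethylsuccinic anhydride; a tosylate silences ring C.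

Key step: step 5

Remarks on the chemistry
- Locants follow the tetralone: C1 is the carbonyl carbon, C4 the aryl-bearing carbon. Ring A is the dimethoxybenzo ring, ring B the cyclohexanone ring, ring C the pendant aryl group. "Tosyloxy" means 4-methylbenzenesulfonyloxy.
- The target is (2S,3R,4R): the 2- and 3-methyl groups are trans, and the 3-methyl and 4-aryl groups are cis.
- Assumption: (S)-t-Bu-PHOX is taken to deliver the (2R,3S) keto acid 7. If the sense of induction is the opposite, (R)-t-Bu-PHOX is used and nothing else changes.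
- Lactone 9 is drawn as its expected major C5 epimer. The minor C5 epimer need not be removed, because C5 is ionised in step 5.
- Compounds 1, 3 and 10 are commercially available.

Step 1
Reactants: 1 5-iodo-2-methoxyphenol
Product: 2 5-iodo-2-methoxyphenyl 4-methylbenzenesulfonate
Conditions: TsCl, Et3N, DMAP (cat.), CH2Cl2, 0 °C → rt
Reagents that add atoms: p-toluenesulfonyl chloride, Cc1ccc(S(Cl)(=O)=O)cc1
Why: O-sulfonylation of a phenol gives a tosylate that should survive the organozinc step and triflic acid and that later deactivates ring C.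

Step 2
Reactants: 3 meso-2,3-dimethylsuccinic acid
Product: 4 cis-3,4-dimethyloxolane-2,5-dione (meso)
Conditions: AcCl (neat), reflux; evaporate
Reagents that add atoms: none
Why: Cyclodehydration of a 1,4-diacid through its mixed anhydride touches neither stereocentre, so the meso acid should give the cis anhydride.

Step 3
Reactants: 2 5-iodo-2-methoxyphenyl 4-methylbenzenesulfonate; 4 cis-3,4-dimethyloxolane-2,5-dione
Product: 7 (2R,3S)-4-[4-methoxy-3-(tosyloxy)phenyl]-2,3-dimethyl-4-oxobutanoic acid, via aryllithium 5 (not isolated), via arylzinc triflate 6 (not isolated)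
Conditions: 2, n-BuLi, THF, −100 °C; Zn(OTf)2, −100 °C → rt; then 4, [Rh(cod)Cl]2 (cat.), (S)-t-Bu-PHOX (cat.), THF, 50 °C; aq. HCl
Reagents that add atoms: none
Why: Rhodium-catalysed enantioselective cross-coupling of a meso cyclic anhydride with an arylzinc (anhydride desymmetrisation): the chiral monovalent rhodium–PHOX complex inserts into one of the two enantiotopic acyl–oxygen bonds, which fixes the absolute configuration, while the two methyl-bearing centres of 4 are carried over unchanged; iodine–lithium exchange at −100 °C should outrun attack on the sulfonate.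

Step 4
Reactants: 7 (2R,3S)-4-[4-methoxy-3-(tosyloxy)phenyl]-2,3-dimethyl-4-oxobutanoic acid
Product: 9 (3R,4S,5S)-5-[4-methoxy-3-(tosyloxy)phenyl]-3,4-dimethyloxolan-2-one, via hydroxy acid 8 (not isolated)
Conditions: LiBH(s-Bu)3 (L-Selectride, 2.2 equiv), THF, −78 → 0 °C; then 2 M HCl, rt
Reagents that add atoms: none
Why: The bulky borohydride should reduce the aryl ketone of the lithium carboxylate in the Felkin–Anh sense (hydride anti to the CH(CH3)CO2Li branch) and acidification closes the γ-lactone by 5-exo-trig acyl substitution, giving mainly the 4,5-trans lactone.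

Step 5
Reactants: 9 (3R,4S,5S)-5-[4-methoxy-3-(tosyloxy)phenyl]-3,4-dimethyloxolan-2-one; 10 veratrole (1,2-dimethoxybenzene)
Product: 12 (2R,3R,4R)-6,7-dimethoxy-4-[4-methoxy-3-(tosyloxy)phenyl]-2,3-dimethyl-3,4-dihydronaphthalen-1(2H)-one, via diaryl acid 11 (not isolated)
Conditions: 10 (3 equiv), TfOH (5 equiv), CH2Cl2, −40 °C → rt
Reagents that add atoms: none
Why: TfOH protonates lactone 9 and heterolysis of its C5–O bond gives a benzylic cation at the future C4, stabilised by the para methoxy group of ring C; veratrole attacks it through the carbon para to a methoxy group to give acid 11, whose carboxyl group is then activated by the excess acid and acylates the veratryl carbon ortho to the new bond and para to the second methoxy group. The closest known reaction type is the one-pot Friedel–Crafts alkylation–acylation of arenes with γ-aryl-γ-butyrolactones to 4-aryl-1-tetralones (Haworth-type closure). Ring B closes as a six-membered ring by intramolecular electrophilic aromatic substitution, 6-exo-dig at the acylium carbon. The one new stereocentre, C4, is set in the intermolecular arylation by 1,2-induction from C3: the cation should hold C3–H in the aryl plane to avoid allylic 1,3-strain, and veratrole should add to the face that carries the methyl group, anti to the larger CH(CH3)CO2H branch, which after closure places the 4-aryl and 3-methyl groups cis. C2 and C3 are carried through from 9 (C2 may partly epimerise in the acid, which step 6 completes in any case). Closure onto ring A and not ring C should be secured by the tosylate, since the only accessible position of ring C is para to the sulfonyloxy group, and excess veratrole at low temperature is used so that capture of the cation outruns loss of the C3 proton.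

Step 6
Reactants: 12 (2R,3R,4R)-6,7-dimethoxy-4-[4-methoxy-3-(tosyloxy)phenyl]-2,3-dimethyl-3,4-dihydronaphthalen-1(2H)-one
Product: 14 (2S,3R,4R)-4-(3-hydroxy-4-methoxyphenyl)-6,7-dimethoxy-2,3-dimethyl-3,4-dihydronaphthalen-1(2H)-one, via 2-epimeric tosylate 13 (not isolated)
Conditions: KOH, MeOH/H2O (degassed), reflux; then aq. HCl
Reagents that add atoms: none
Why: Hydroxide cleaves the aryl sulfonate at sulfur and, through the potassium enolate, should equilibrate C2 to the more stable epimer with the 2- and 3-methyl groups trans-diequatorial and the 4-aryl group pseudoaxial (base-mediated epimerisation), while C3 and C4 are not acidic under these conditions.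

Compound list
1 | 5-iodo-2-methoxyphenol | COc1ccc(I)cc1O | starting material
2 | 5-iodo-2-methoxyphenyl 4-methylbenzenesulfonate | COc1ccc(I)cc1OS(=O)(=O)c1ccc(C)cc1 | intermediate
3 | meso-2,3-dimethylsuccinic acid, (2R,3S)-2,3-dimethylbutanedioic acid | OC(=O)[C@H](C)[C@H](C)C(=O)O | starting material
4 | cis-3,4-dimethyloxolane-2,5-dione, (3R,4S), meso | O=C1[C@H](C)[C@H](C)C(=O)O1 | intermediate
5 | [4-methoxy-3-(tosyloxy)phenyl]lithium | [Li]c1ccc(OC)c(OS(=O)(=O)c2ccc(C)cc2)c1 | intermediate
6 | [4-methoxy-3-(tosyloxy)phenyl]zinc trifluoromethanesulfonate | FC(F)(F)S(=O)(=O)O[Zn]c1ccc(OC)c(OS(=O)(=O)c2ccc(C)cc2)c1 | intermediate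
7 | (2R,3S)-4-[4-methoxy-3-(tosyloxy)phenyl]-2,3-dimethyl-4-oxobutanoic acid | OC(=O)[C@H](C)[C@H](C)C(=O)c1ccc(OC)c(OS(=O)(=O)c2ccc(C)cc2)c1 | intermediate
8 | (2R,3S,4S)-4-hydroxy-4-[4-methoxy-3-(tosyloxy)phenyl]-2,3-dimethylbutanoic acid | OC(=O)[C@H](C)[C@H](C)[C@H](O)c1ccc(OC)c(OS(=O)(=O)c2ccc(C)cc2)c1 | intermediate
9 | (3R,4S,5S)-5-[4-methoxy-3-(tosyloxy)phenyl]-3,4-dimethyloxolan-2-one (3,4-cis, 4,5-trans) | O=C1[C@H](C)[C@H](C)[C@@H](c2ccc(OC)c(OS(=O)(=O)c3ccc(C)cc3)c2)O1 | intermediate
10 | veratrole (1,2-dimethoxybenzene) | COc1ccccc1OC | starting material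
11 | (2R,3R,4S)-4-(3,4-dimethoxyphenyl)-4-[4-methoxy-3-(tosyloxy)phenyl]-2,3-dimethylbutanoic acid | OC(=O)[C@H](C)[C@H](C)[C@@H](c1ccc(OC)c(OC)c1)c1ccc(OC)c(OS(=O)(=O)c2ccc(C)cc2)c1 | intermediate
12 | (2R,3R,4R)-6,7-dimethoxy-4-[4-methoxy-3-(tosyloxy)phenyl]-2,3-dimethyl-3,4-dihydronaphthalen-1(2H)-one (2,3-cis, 3,4-cis) | COc1ccc([C@@H]2c3cc(OC)c(OC)cc3C(=O)[C@H](C)[C@@H]2C)cc1OS(=O)(=O)c1ccc(C)cc1 | intermediate
13 | (2S,3R,4R)-6,7-dimethoxy-4-[4-methoxy-3-(tosyloxy)phenyl]-2,3-dimethyl-3,4-dihydronaphthalen-1(2H)-one (2,3-trans, 3,4-cis) | COc1ccc([C@@H]2c3cc(OC)c(OC)cc3C(=O)[C@@H](C)[C@@H]2C)cc1OS(=O)(=O)c1ccc(C)cc1 | intermediate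
14 | (2S,3R,4R)-4-(3-hydroxy-4-methoxyphenyl)-6,7-dimethoxy-2,3-dimethyl-3,4-dihydronaphthalen-1(2H)-one | COc1ccc([C@@H]2c3cc(OC)c(OC)cc3C(=O)[C@@H](C)[C@@H]2C)cc1O | target

Total step count: 6
Longest linear sequence: 5 steps (1 → 2 → 7 → 9 → 12 → 14; step 2 is a one-step branch)

Steps most likely to fail

1. Step 5 (key step). Three things may go wrong. Veratrole may capture the benzylic cation with poor facial selectivity, which leads into the 3,4-trans series. The cation may lose the C3 proton to a styrene, and re-protonation would erode the C3 configuration. The activated acid may acylate free veratrole instead of closing the ring. Fallback: the two bonds are made in separate flasks, so that the C4 epimers can be separated before ring closure. It sets out from 9. The arylation alone is run with veratrole and TfOH (1.1 equiv) in CH2Cl2 at −78 → −30 °C, where the carboxylic acid should not be activated. Acid 11 is isolated and freed from its C4 epimer by crystallisation or chromatography. Oxalyl chloride and catalytic DMF convert 11 into (2R,3R,4S)-4-(3,4-dimethoxyphenyl)-4-[4-methoxy-3-(tosyloxy)phenyl]-2,3-dimethylbutanoyl chloride F1, which is cyclised with SnCl4 in CH2Cl2 at −78 °C by intramolecular Friedel–Crafts acylation. The sequence comes back to the route at 12.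

2. Step 3. The aryllithium may attack a sulfonate ester before it is transmetalated to zinc, or the insertion into the enantiotopic acyl–oxygen bonds may be insufficiently selective. Fallback: the aryl ketone is built without an aryl-metal reagent. It sets out from 4. Alkaloid-catalysed methanolysis ((DHQ)2AQN, MeOH, Et2O, −20 °C; the pseudo-enantiomeric (DHQD)2AQN if the other hemiester forms) should give (2S,3R)-4-methoxy-2,3-dimethyl-4-oxobutanoic acid F2. Oxalyl chloride converts it into methyl (2R,3S)-4-chloro-2,3-dimethyl-4-oxobutanoate F3. Friedel–Crafts acylation of 2-methoxyphenyl 4-methylbenzenesulfonate F4 (from guaiacol and TsCl) with F3 and AlCl3 in CH2Cl2 at 0 °C, para to the methoxy group, should give methyl (2R,3S)-4-[4-methoxy-3-(tosyloxy)phenyl]-2,3-dimethyl-4-oxobutanoate F5. L-Selectride reduction of F5 and treatment with TsOH in toluene close the lactone with loss of methanol, and the sequence comes back to the route at 9.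

3. Step 6. The enolate and the phenoxide may be oxidised or may condense in hot hydroxide, or cleavage of the sulfur–oxygen bond may stay incomplete. Fallback: the ketone is masked by reduction while the sulfonate is cleaved. It sets out from 12. DBU in toluene at rt epimerises C2 and should give 13, which is isolated. NaBH4 in MeOH/THF reduces it to (2S,3R,4R)-6,7-dimethoxy-4-[4-methoxy-3-(tosyloxy)phenyl]-2,3-dimethyl-1,2,3,4-tetrahydronaphthalen-1-ol F6 (C1 epimer mixture). KOH in MeOH/H2O at reflux then cleaves the tosylate with no enolisable ketone present and gives (2S,3R,4R)-4-(3-hydroxy-4-methoxyphenyl)-6,7-dimethoxy-2,3-dimethyl-1,2,3,4-tetrahydronaphthalen-1-ol F7 (C1 epimer mixture). MnO2 in CH2Cl2 re-oxidises the benzylic alcohol, and the sequence comes back to the route at 14.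

Further compounds
F1 | step 5 | (2R,3R,4S)-4-(3,4-dimethoxyphenyl)-4-[4-methoxy-3-(tosyloxy)phenyl]-2,3-dimethylbutanoyl chloride | ClC(=O)[C@H](C)[C@H](C)[C@@H](c1ccc(OC)c(OC)c1)c1ccc(OC)c(OS(=O)(=O)c2ccc(C)cc2)c1
F2 | step 3 | (2S,3R)-4-methoxy-2,3-dimethyl-4-oxobutanoic acid | COC(=O)[C@H](C)[C@H](C)C(=O)O
F3 | step 3 | methyl (2R,3S)-4-chloro-2,3-dimethyl-4-oxobutanoate | COC(=O)[C@H](C)[C@H](C)C(=O)Cl
F4 | step 3 | 2-methoxyphenyl 4-methylbenzenesulfonate | COc1ccccc1OS(=O)(=O)c1ccc(C)cc1
F5 | step 3 | methyl (2R,3S)-4-[4-methoxy-3-(tosyloxy)phenyl]-2,3-dimethyl-4-oxobutanoate | COC(=O)[C@H](C)[C@H](C)C(=O)c1ccc(OC)c(OS(=O)(=O)c2ccc(C)cc2)c1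
F6 | step 6 | (2S,3R,4R)-6,7-dimethoxy-4-[4-methoxy-3-(tosyloxy)phenyl]-2,3-dimethyl-1,2,3,4-tetrahydronaphthalen-1-ol (C1 epimer mixture) | COc1ccc([C@@H]2c3cc(OC)c(OC)cc3C(O)[C@@H](C)[C@@H]2C)cc1OS(=O)(=O)c1ccc(C)cc1
F7 | step 6 | (2S,3R,4R)-4-(3-hydroxy-4-methoxyphenyl)-6,7-dimethoxy-2,3-dimethyl-1,2,3,4-tetrahydronaphthalen-1-ol (C1 epimer mixture) | COc1ccc([C@@H]2c3cc(OC)c(OC)cc3C(O)[C@@H](C)[C@@H]2C)cc1O
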